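## The problem

Target 33 is an ent-labdane: a trans-fused decalin (ring A = C1–C5 and C10, ring B = C5–C10) with quaternary C4 and C10, a C7=C8 alkene bearing the C8 methyl group, and at C9 a five-carbon chain that ends in an E-trisubstituted allylic ester. Four ring stereocentres (C3, C5, C9, C10) must be set in absolute terms and C13=C14 must be E; the fifth stereocentre lies in the 3-methylpentanoyl group and can be bought. C10 is quaternary and cannot be corrected later, so it has to come first and then control the rest: its axial methyl group decides the face from which H5 and H9 are delivered. The C3 oxygen is the awkward centre, because it is axial, syn to H5 and anti to the C10 methyl, which simple hydride reduction of a trans-fused 4,4-dimethyl-3-ketone does not give. Three groups will not survive rough treatment: the malonic half ester (decarboxylation, acyl transfer), the primary allylic ester (ionisation, hydrolysis) and the C7=C8 alkene, which acid moves to the tetrasubstituted C8=C9 position. Both acyl groups therefore go on last and the alkene is made late. The feature that opens the route is C4: it carries two methyl groups and lies between the oxygenated C3 and the ring-fusion carbon C5, so it can be the fully substituted α-carbon of a C3-ketone enolate that adds to a C5 ketone. The tertiary C5 hydroxyl formed in this way stands 1,3 to C3 and can pass configuration on to C3 before it is exchanged for H5.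

## Retrosynthesis

**Acyl groups.** The two acyl C–O bonds are cut first: 33 goes back to alcohol 31 and Meldrum's acid 32, and 31 to diol 29 and acid 30. Both esters are the most fragile parts of the molecule, so they should arrive last. The order follows reactivity: the primary allylic hydroxyl of 29 is acylated beside the hindered axial C3 hydroxyl, which then opens 32 under neutral conditions, so the malonate needs no protecting group. The forward steps must avoid acid or base strong enough to move the C7=C8 alkene.

**C13=C14.** Diol 29 comes from enoate 28 and this from methyl ketone 27 by cutting the C13=C14 bond. The neighbouring cut at C12–C13 (coupling of a C12 organometallic with an E-iodoalkene) would need a C12 handle and a separate fragment. The ketone cut instead keeps the chain as a masked 3-oxobutyl group, bought as bromide 19, with no alkene that could compete during the ring-B chemistry. One hydride reduction of 28 then frees both hydroxyls of 29. The olefination must be E-selective.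

**C8–C17 and the position of the ring alkene.** Ketone 27 (through ketal 26) is cut at the C8–methyl bond to enol triflate 25 and further to C8 ketone 24. A C8 ketone is the precursor from which the alkene position is unambiguous: kinetic enolisation goes to the C7 methylene and away from the hindered C9 methine, whereas dehydration of a C8 carbinol could give three alkenes. In 24, C9 is α to the carbonyl and its equatorial chain is the stable configuration, which secures this centre a second time.

**C9–C11 and the shift of oxygen from C9 to C8.** Ketone 24 comes from alcohol 23 and alkene 21, and 21 is cut at C9–C11 to enol triflate 18 and zinc reagent 20 (from 19); 18 comes from C9 ketone 17. C9 carries oxygen in this series, so it is the natural place for a cross-coupling, and hydroboration then moves the oxygen to C8 and delivers H9 anti to the C10 methyl. Two other ways were weighed and set aside: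
- Methylenation of a C9 enone and hydroboration would give a C11 alcohol, whose extension needs substitution at a neopentyl-type carbon with elimination as the easy escape.
- A sigmatropic shift from a C7 oxygen would deliver carbon to the wrong face of C9.

**Ring A stereocentres.** Ketone 17 is traced through 16, 15, 14, 13 and 12 to ketol 11 without cutting a skeletal bond. H5 comes from hydrogenation of the C5=C6 alkene of 15 directed by oxygen on the face opposite the C10 methyl. The alkene comes from dehydration of the tertiary C5 hydroxyl of 13, which can only eliminate towards C6. The C3 configuration of 12 comes from hydride delivered by the C5 hydroxyl of 11. In this way one aldol stereocentre fixes C3 and then C5.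

**C4–C5 (key disconnection).** Ketol 11 is cut at C4–C5 to keto-enone 9. No neighbouring cut in ring A makes a quaternary carbon and a ring-fusion carbon in one bond with the gem-dimethyl group already in the reagent. The precursor is monocyclic with only the C9 and C10 stereocentres. The forward reaction must generate the C4 enolate regiospecifically and make it add to a hindered ketone, which a hydride-triggered reductive aldol does.

**Precursor.** Enone 9 goes back through 8, 7 and 6 to allyl ketone 4 (chain extension of the allyl group by three carbons) and through ketol 3 to dione 2 and dione 1. The enzymatic reduction of 2 sets C10 by distinguishing two enantiotopic carbonyls; the carbinol it leaves at C9 is later the handle for the side chain.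

## Roads not taken

**Alternative 1:** Both rings are cut at once, through C5–C10 and C8–C9. This unfolds the decalin to the acyclic trienyl imide A1, a geranate-type chain whose C5–C8 silyloxydiene faces its own C9=C10 enoyl imide. Forward, [Cu(tBu-box)](SbF6)2 (divalent copper) would chelate the imide and drive an intramolecular Diels–Alder reaction to the trans-fused bicycle A2.
- Merits: two rings, two skeletal bonds and four stereocentres (C5, C8, C9, C10) from an achiral chain in one catalytic enantioselective step. C9 arrives already bonded to the future C11 on the correct face, and C8 arrives oxygenated. In ring construction this road is clearly shorter than the chosen one, which needs seven steps to reach 9 and seven more (steps 14–20) to move oxygen from C9 to C8 and attach C11 and the C8 methyl.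
- Weak points: the dienophile carbon C10 is β,β-disubstituted, which sharply lowers the reactivity of chelated enoyl imides, and the diene terminus C5 is attached to quaternary C4. The C5–C10 bond would thus join two crowded carbons in a step whose rate and endo/exo control are both uncertain. The C6=C7 alkene of A2 is in the wrong place, the imide carbon must be extended at a neopentyl-type C11, and the axial C3 alcohol would rest on reagent control alone.
- Comparison: against the better step count the chosen plan sets a ring closure that is intramolecular at the crowded bond and a C3 centre fixed by relay from C5.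

**Alternative 2:** Ring A is cut at C2=C3, which leads to the ring-B enone A3 with an allyl group on C10 and a 1,1-dimethylallyl group on C5. The second-generation Grubbs catalyst would close ring A with loss of ethene to give A4. Epoxidation of the new alkene from the face away from the C10 methyl and trans-diaxial hydride opening would then place the C3 hydroxyl axial.
- Merits: stereoelectronic epoxide opening is a more dependable way to the axial C3 alcohol than any ketone reduction. A4 also already holds the C8 methyl, the C7=C8 alkene and a C9 carbonyl, so its ring-B end game would be shorter than steps 14–20 here.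
- Weak points: the difficulty moves into A3. The C4–C5 bond between a quaternary carbon and a carbon next to quaternary C10 must be made intermolecularly, and the C5/C10 relation must be set before ring A exists to enforce it. Absolute configuration needs a separate solution, metathesis at a vinyl group on a quaternary carbon is slow, and the conjugated C9 ketone of A4 offers no easy way to add the chain with H9 on the right face.
- Comparison: the chosen plan sets against it a C4–C5 bond made intramolecularly, a gem-dimethyl group that comes with the ring closure, and C10 from one enzymatic step.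

**Alternative 3:** Ring A is cut at C1–C10 and C4–C5 into the aminosiloxydiene A5 and the E enal A6. A Diels–Alder reaction catalysed by [Cr(salen)]SbF6 (trivalent chromium), with acid work-up and loss of the amine, would give enone A7. A7 has quaternary C10, C5 and the C3 carbonyl in place and the allyl group cis to the methyl group.
- Merits: catalytic asymmetric construction of the quaternary centre from two small achiral pieces in one step. This is at least as short to an enantioenriched ring A as the enzymatic route is to 4, and it does not depend on a whole-cell reduction.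
- Weak points: A6 is an α,β-disubstituted enal and a sluggish dienophile for this catalyst class. A7 lacks the C4 gem-dimethyl group, which would have to be put in by double alkylation next to C5. Ring B is absent and must be built from the aldehyde (C9) and the allyl group (C6–C8), with the C8 methyl, the C7=C8 alkene and the C9 chain still to come. C3 is again left to reagent control.
- Comparison: after its key step this is the longest road. The chosen plan has ring B from the start and gets C4 fully substituted in the ring closure.

Key step: step 8

Remark on the chemistry: the yeast reduction of 2 is taken to give the (2S,3S)-ketol 3 as the major, separable stereoisomer, the one needed for C10 of the target. Bicyclic compounds are numbered as in the labdane skeleton (C20 = methyl on C10, C17 = methyl on C8).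

## Route

Step 1
Reactants: 1 2-methylcyclohexane-1,3-dione
Product: 2 2-allyl-2-methylcyclohexane-1,3-dione
Conditions: allyl bromide, NaOH, H2O, rt
Reagents that add atoms: allyl bromide, C=CCBr
Why: C-Alkylation of the stabilised dione enolate with a soft allylic halide in water favours carbon over oxygen and stops at the quaternary centre; no stereocentre is formed.

Step 2
Reactants: 2 2-allyl-2-methylcyclohexane-1,3-dione
Product: 3 (2S,3S)-2-allyl-3-hydroxy-2-methylcyclohexanone
Conditions: baker's yeast, sucrose, H2O, 30 °C
Reagents that add atoms: none
Why: Enantiotopic-group-selective bioreduction: the yeast ketoreductases reduce one of the two carbonyls from one face, which gives the (S)-carbinol and with it the (S) quaternary centre (later C10); the minor diastereomer is removed by chromatography.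

Step 3
Reactants: 3 (2S,3S)-2-allyl-3-hydroxy-2-methylcyclohexanone
Product: 4 (2S,3S)-2-allyl-3-(tert-butyldimethylsilyloxy)-2-methylcyclohexanone
Conditions: TBSOTf, 2,6-lutidine, CH2Cl2, −78 → 0 °C
Reagents that add atoms: tert-butyldimethylsilyl trifluoromethanesulfonate, CC(C)(C)[Si](C)(C)OS(=O)(=O)C(F)(F)F
Why: Silylation with the silyl triflate and a non-nucleophilic base protects the hindered carbinol without retro-aldol cleavage of the β-hydroxy ketone.

Step 4
Reactants: 4 (2S,3S)-2-allyl-3-(tert-butyldimethylsilyloxy)-2-methylcyclohexanone
Product: 6 (2S,3S)-3-(tert-butyldimethylsilyloxy)-2-(3-hydroxypropyl)-2-methylcyclohexanone, via catechol boronate 5 (not isolated)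
Conditions: catecholborane, RhCl(PPh3)3 (2 mol %), THF, rt; then NaOH, H2O2, 0 °C
Reagents that add atoms: hydrogen peroxide, OO
Why: Rhodium-catalysed hydroboration is anti-Markovnikov at the terminal alkene and, unlike uncatalysed boranes, leaves the hindered ketone alone; alkaline peroxide then replaces boron by hydroxyl.

Step 5
Reactants: 6 (2S,3S)-3-(tert-butyldimethylsilyloxy)-2-(3-hydroxypropyl)-2-methylcyclohexanone
Product: 7 (2S,3S)-3-(tert-butyldimethylsilyloxy)-2-methyl-2-(3-oxopropyl)cyclohexanone
Conditions: Dess–Martin periodinane, NaHCO3, CH2Cl2, 0 °C → rt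
Reagents that add atoms: none
Why: Dess–Martin oxidation of the primary alcohol stops at the aldehyde; the buffered medium spares the silyl ether and the α-quaternary ketone.

Step 6
Reactants: 7 (2S,3S)-3-(tert-butyldimethylsilyloxy)-2-methyl-2-(3-oxopropyl)cyclohexanone
Product: 8 (2S,3S)-3-(tert-butyldimethylsilyloxy)-2-(3-hydroxy-4-methylpent-4-enyl)-2-methylcyclohexanone
Conditions: CH2=C(CH3)MgBr, THF, −78 °C; NH4Cl
Reagents that add atoms: isopropenylmagnesium bromide, C=C(C)[Mg]Br
Why: Grignard 1,2-addition at low temperature discriminates the unhindered aldehyde from the α-quaternary ring ketone; the new carbinol centre forms as a mixture and is erased in step 7.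

Step 7
Reactants: 8 (2S,3S)-3-(tert-butyldimethylsilyloxy)-2-(3-hydroxy-4-methylpent-4-enyl)-2-methylcyclohexanone
Product: 9 (2S,3S)-3-(tert-butyldimethylsilyloxy)-2-methyl-2-(4-methyl-3-oxopent-4-enyl)cyclohexanone
Conditions: Dess–Martin periodinane, NaHCO3, CH2Cl2, 0 °C
Reagents that add atoms: none
Why: Dess–Martin oxidation of the allylic alcohol gives the isopropenyl ketone under neutral conditions that avoid conjugate addition to the enone or its polymerisation.

Step 8
Reactants: 9 (2S,3S)-3-(tert-butyldimethylsilyloxy)-2-methyl-2-(4-methyl-3-oxopent-4-enyl)cyclohexanone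
Product: 11 (5S,9S,10S)-9-(tert-butyldimethylsilyloxy)-5-hydroxy-4,4,10-trimethyl-cis-decalin-3-one, via C5 siloxane ether 10 (not isolated)
Conditions: [(Ph3P)CuH]6 (5 mol %), (Me2HSi)2O, toluene, −40 → 0 °C; then AcOH, THF/H2O, rt
Reagents that add atoms: none
Why: The copper hydride (monovalent copper) transfers hydride to the unsubstituted CH2 terminus of the isopropenyl ketone and leaves the ring ketone alone, which gives a copper enolate whose carbon C4 already bears both methyl groups, so no enolate geometry is at issue. This enolate adds to the only ketone, C5, through a chelated chair (Zimmerman–Traxler) array in which copper bridges the two oxygens; this forms C4–C5 and closes ring A in a 6-(enolexo)-exo-trig mode. The closest known reaction type is the copper-hydride reductive aldol cyclization of keto-enones, here stretched to an α,α-disubstituted enolate. The new C5 centre is controlled by C10 through the tether: in the chelated array the chain on C10 and the forming bond take the cis-fused arrangement, with the C5 hydroxyl on the face of the C10 methyl, as aldol closures onto 2,2-disubstituted cyclohexanones generally do, and the C9 silyl ether stays equatorial. σ-Bond metathesis of the copper aldolate with Si–H gives siloxane ether 10 and returns Cu–H, which takes the aldolate out of the retro-aldol equilibrium; dilute acetic acid then cleaves the labile siloxane and leaves the C9 silyl ether. The step needs C–C bond formation to outrun silylation or protonation of the enolate; the six-membered chelate and the absence of any other electrophile favour this, and the ketol cannot dehydrate towards C4 or C10.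

Step 9
Reactants: 11 (5S,9S,10S)-9-(tert-butyldimethylsilyloxy)-5-hydroxy-4,4,10-trimethyl-cis-decalin-3-one
Product: 12 9-(tert-butyldimethylsilyloxy)-4,4,10-trimethyl-cis-decalin-3,5-diol (3-OH anti to 5-OH)
Conditions: Me4NBH(OAc)3, MeCN/AcOH (1:1), −30 → 0 °C
Reagents that add atoms: none
Why: Evans–Saksena reduction: the tertiary C5 hydroxyl exchanges an acetate on boron and delivers hydride to the C3 carbonyl on its own face, so the new C3 hydroxyl is anti to the C5 hydroxyl and therefore trans to the C10 methyl. Steric approach control is expected to favour the same isomer, because the axial C5–C6 bond screens the other trajectory.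

Step 10
Reactants: 12 9-(tert-butyldimethylsilyloxy)-4,4,10-trimethyl-cis-decalin-3,5-diol (3-OH anti to 5-OH)
Product: 13 3-benzoyloxy-9-(tert-butyldimethylsilyloxy)-4,4,10-trimethyl-cis-decalin-5-ol
Conditions: BzCl, DMAP, pyridine, rt
Reagents that add atoms: benzoyl chloride, O=C(Cl)c1ccccc1
Why: DMAP-catalysed acylation takes only the secondary C3 hydroxyl, since the tertiary C5 hydroxyl between two quaternary carbons is inert; the benzoate has no α-hydrogen to interfere with the later amide bases and is removed without an extra step in step 23.

Step 11
Reactants: 13 3-benzoyloxy-9-(tert-butyldimethylsilyloxy)-4,4,10-trimethyl-cis-decalin-5-ol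
Product: 14 3-benzoyloxy-9-(tert-butyldimethylsilyloxy)-4,4,10-trimethyloctalin with C5=C6 alkene
Conditions: SOCl2, pyridine, 0 °C
Reagents that add atoms: none
Why: Dehydration of the tertiary alcohol through its chlorosulfite by anti elimination; C4 and C10 carry no hydrogen, so the alkene can only form towards C6.

Step 12
Reactants: 14 3-benzoyloxy-9-(tert-butyldimethylsilyloxy)-4,4,10-trimethyloctalin with C5=C6 alkene
Product: 15 3-benzoyloxy-4,4,10-trimethyloctalin-9-ol with C5=C6 alkene
Conditions: HF·pyridine, THF, 0 °C → rt
Reagents that add atoms: none
Why: Fluoride-driven cleavage of the Si–O bond frees the C9 hydroxyl; buffered HF leaves the benzoate and the hindered trisubstituted alkene untouched.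

Step 13
Reactants: 15 3-benzoyloxy-4,4,10-trimethyloctalin-9-ol with C5=C6 alkene
Product: 16 3-benzoyloxy-4,4,10-trimethyl-trans-decalin-9-ol (H5 and 3-O and 9-OH all trans to the C10 methyl)
Conditions: H2 (1 atm), [Ir(cod)(PCy3)(py)]PF6 (5 mol %), CH2Cl2, rt
Reagents that add atoms: none
Why: Hydroxyl-directed homogeneous hydrogenation: the cationic monovalent iridium complex binds the C9 hydroxyl (and the C3 ester carbonyl), both on the face opposite the C10 methyl, and delivers hydrogen to C5=C6 from that face. H5 is thus set anti to the C10 methyl (trans-fused decalin) and syn to the C3 oxygen.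

Step 14
Reactants: 16 3-benzoyloxy-4,4,10-trimethyl-trans-decalin-9-ol (H5 and 3-O and 9-OH all trans to the C10 methyl)
Product: 17 3-benzoyloxy-4,4,10-trimethyl-trans-decalin-9-one
Conditions: Dess–Martin periodinane, NaHCO3, CH2Cl2, rt
Reagents that add atoms: none
Why: Dess–Martin oxidation of the axial C9 alcohol; the new ketone can enolise only towards C8 because C10 is quaternary.

Step 15
Reactants: 17 3-benzoyloxy-4,4,10-trimethyl-trans-decalin-9-one
Product: 18 3-benzoyloxy-4,4,10-trimethyl-trans-octal-8-en-9-yl trifluoromethanesulfonate
Conditions: KN(SiMe3)2, PhNTf2, THF, −78 → 0 °C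
Reagents that add atoms: N-phenylbis(trifluoromethanesulfonimide), O=S(=O)(N(c1ccccc1)S(=O)(=O)C(F)(F)F)C(F)(F)F
Why: Enolisation is possible only towards C8, and O-sulfonylation of the potassium enolate gives the C8=C9 enol triflate; the benzoate has no acidic hydrogen.

Step 16
Reactants: 18 3-benzoyloxy-4,4,10-trimethyl-trans-octal-8-en-9-yl trifluoromethanesulfonate; 19 2-(2-bromoethyl)-2-methyl-1,3-dioxolane
Product: 21 3-benzoyloxy-13,13-ethylenedioxy-14,15,17-trinorlabd-8-ene, via alkylzinc bromide 20 (not isolated)
Conditions: 19, Zn, LiCl, THF, 40 °C; then 18, Pd(dppf)Cl2 (5 mol %), THF, 50 °C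
Reagents that add atoms: none
Why: Negishi coupling: zinc insertion into bromide 19 gives alkylzinc 20, which transmetalates to the vinylpalladium formed by oxidative addition of zerovalent palladium into the C9–O bond of the triflate. This makes C9–C11 with the C13 carbonyl masked; esters and acetals are tolerated.

Step 17
Reactants: 21 3-benzoyloxy-13,13-ethylenedioxy-14,15,17-trinorlabd-8-ene
Product: 23 3-benzoyloxy-13,13-ethylenedioxy-14,15,17-trinorlabdan-8-ol (8-OH and H9 trans to the C10 methyl), via C8 alkylborane 22 (not isolated)
Conditions: BH3·SMe2, THF, 0 °C → rt; then NaOH, H2O2, 0 °C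
Reagents that add atoms: hydrogen peroxide, OO
Why: Hydroboration–oxidation: boron adds to the less substituted C8 and hydrogen to C9, both from the face opposite the axial C10 methyl. H9 is thus set anti to that methyl with the side chain equatorial; the C8 configuration is immaterial.

Step 18
Reactants: 23 3-benzoyloxy-13,13-ethylenedioxy-14,15,17-trinorlabdan-8-ol (8-OH and H9 trans to the C10 methyl)
Product: 24 3-benzoyloxy-13,13-ethylenedioxy-14,15,17-trinorlabdan-8-one (H9 trans to the C10 methyl)
Conditions: Dess–Martin periodinane, NaHCO3, CH2Cl2, rt
Reagents that add atoms: none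
Why: Dess–Martin oxidation to the C8 ketone; C9 is now α to the carbonyl, and its equatorial side chain is the thermodynamic configuration, so any C9 epimer would converge on 24.

Step 19
Reactants: 24 3-benzoyloxy-13,13-ethylenedioxy-14,15,17-trinorlabdan-8-one (H9 trans to the C10 methyl)
Product: 25 3-benzoyloxy-13,13-ethylenedioxy-14,15,17-trinorlabd-7-en-8-yl trifluoromethanesulfonate
Conditions: KN(SiMe3)2, PhNTf2, THF, −78 °C
Reagents that add atoms: N-phenylbis(trifluoromethanesulfonimide), O=S(=O)(N(c1ccccc1)S(=O)(=O)C(F)(F)F)C(F)(F)F
Why: Kinetic deprotonation at the less hindered C7 methylene and O-sulfonylation fix the alkene at C7=C8; the C9 methine next to quaternary C10 is not touched, so C9 keeps its configuration.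

Step 20
Reactants: 25 3-benzoyloxy-13,13-ethylenedioxy-14,15,17-trinorlabd-7-en-8-yl trifluoromethanesulfonate
Product: 26 (3S,5S,9R,10S)-3-benzoyloxy-13,13-ethylenedioxy-14,15-dinorlabd-7-ene
Conditions: MeZnCl, Pd(PPh3)4 (5 mol %), THF, 50 °C
Reagents that add atoms: methylzinc chloride, C[Zn]Cl
Why: Negishi methylation of the enol triflate installs C17 on C8 with the alkene position retained; the benzoate and the acetal are inert to the organozinc.

Step 21
Reactants: 26 (3S,5S,9R,10S)-3-benzoyloxy-13,13-ethylenedioxy-14,15-dinorlabd-7-ene
Product: 27 (3S,5S,9R,10S)-3-benzoyloxy-14,15-dinorlabd-7-en-13-one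
Conditions: 1 M HCl, THF, rt
Reagents that add atoms: water, O
Why: Acid-catalysed acetal hydrolysis frees the methyl ketone; dilute acid at room temperature is too weak to move the C7=C8 alkene or cleave the benzoate.

Step 22
Reactants: 27 (3S,5S,9R,10S)-3-benzoyloxy-14,15-dinorlabd-7-en-13-one
Product: 28 ethyl (3S,5S,9R,10S,13E)-3-benzoyloxylabda-7,13-dien-15-oate
Conditions: (EtO)2P(O)CH2CO2Et, NaH, THF, 0 → 50 °C
Reagents that add atoms: triethyl phosphonoacetate, CCOC(=O)CP(=O)(OCC)OCC
Why: Horner–Wadsworth–Emmons olefination of the methyl ketone adds C14 and C15; the E isomer (ester trans to the larger chain) is expected to predominate, and the minor Z isomer is removed by chromatography.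

Step 23
Reactants: 28 ethyl (3S,5S,9R,10S,13E)-3-benzoyloxylabda-7,13-dien-15-oate
Product: 29 (3S,5S,9R,10S,13E)-labda-7,13-diene-3,15-diol
Conditions: i-Bu2AlH (excess), CH2Cl2, −78 → 0 °C; aq. potassium sodium tartrate
Reagents that add atoms: none
Why: The aluminium hydride reduces the enoate 1,2 to the allylic alcohol and cleaves the benzoate at its acyl C–O bond in the same operation, so C3 keeps its configuration and neither alkene is touched.

Step 24
Reactants: 29 (3S,5S,9R,10S,13E)-labda-7,13-diene-3,15-diol; 30 (S)-3-methylpentanoic acid
Product: 31 (3S,5S,9R,10S,13E)-3-hydroxylabda-7,13-dien-15-yl (S)-3-methylpentanoate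
Conditions: EDC·HCl, DMAP (cat.), CH2Cl2, 0 °C
Reagents that add atoms: none
Why: Steglich esterification: the primary allylic hydroxyl reacts far faster than the axial C3 hydroxyl next to quaternary C4, and the stereocentre of the acid is not enolised under these conditions.

Step 25
Reactants: 31 (3S,5S,9R,10S,13E)-3-hydroxylabda-7,13-dien-15-yl (S)-3-methylpentanoate; 32 Meldrum's acid
Product: 33 (3S,5S,9R,10S,13E)-3-(carboxyacetoxy)labda-7,13-dien-15-yl (S)-3-methylpentanoate
Conditions: toluene, 90 °C
Reagents that add atoms: none
Why: Thermal ring opening of Meldrum's acid by the alcohol with loss of acetone gives the malonic half ester directly; the neutral conditions spare the allylic ester and the C7=C8 alkene.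

## Compound list

1 | 2-methylcyclohexane-1,3-dione | CC1C(=O)CCCC1=O | starting material
2 | 2-allyl-2-methylcyclohexane-1,3-dione | C=CCC1(C)C(=O)CCCC1=O | intermediate
3 | (2S,3S)-2-allyl-3-hydroxy-2-methylcyclohexanone | C=CC[C@@]1(C)[C@@H](O)CCCC1=O | intermediate
4 | (2S,3S)-2-allyl-3-(tert-butyldimethylsilyloxy)-2-methylcyclohexanone | C=CC[C@@]1(C)[C@@H](O[Si](C)(C)C(C)(C)C)CCCC1=O | intermediate
5 | catechol boronate of 4 (1,3,2-benzodioxaborol-2-yl at the chain terminus) | c1ccc2OB(CCC[C@@]3(C)[C@@H](O[Si](C)(C)C(C)(C)C)CCCC3=O)Oc2c1 | intermediate
6 | (2S,3S)-3-(tert-butyldimethylsilyloxy)-2-(3-hydroxypropyl)-2-methylcyclohexanone | OCCC[C@@]1(C)[C@@H](O[Si](C)(C)C(C)(C)C)CCCC1=O | intermediate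
7 | (2S,3S)-3-(tert-butyldimethylsilyloxy)-2-methyl-2-(3-oxopropyl)cyclohexanone | O=CCC[C@@]1(C)[C@@H](O[Si](C)(C)C(C)(C)C)CCCC1=O | intermediate
8 | (2S,3S)-3-(tert-butyldimethylsilyloxy)-2-(3-hydroxy-4-methylpent-4-enyl)-2-methylcyclohexanone (both carbinol epimers) | CC(=C)C(O)CC[C@@]1(C)[C@@H](O[Si](C)(C)C(C)(C)C)CCCC1=O | intermediate
9 | (2S,3S)-3-(tert-butyldimethylsilyloxy)-2-methyl-2-(4-methyl-3-oxopent-4-enyl)cyclohexanone | CC(=C)C(=O)CC[C@@]1(C)[C@@H](O[Si](C)(C)C(C)(C)C)CCCC1=O | intermediate
10 | 5-O-(1,1,3,3-tetramethyldisiloxanyl) ether of ketol 11 | CC(C)(C)[Si](C)(C)O[C@H]1CCC[C@@]2(O[Si](C)(C)O[SiH](C)C)C(C)(C)C(=O)CC[C@@]12C | intermediate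
11 | (5S,9S,10S)-9-(tert-butyldimethylsilyloxy)-5-hydroxy-4,4,10-trimethyl-cis-decalin-3-one (5-OH cis to the C10 methyl; 9-O trans to it) | CC(C)(C)[Si](C)(C)O[C@H]1CCC[C@@]2(O)C(C)(C)C(=O)CC[C@@]12C | intermediate
12 | 9-(tert-butyldimethylsilyloxy)-4,4,10-trimethyl-cis-decalin-3,5-diol (3-OH anti to 5-OH; 3-O and 9-O trans to the C10 methyl) | CC(C)(C)[Si](C)(C)O[C@H]1CCC[C@@]2(O)C(C)(C)[C@@H](O)CC[C@@]12C | intermediate
13 | 3-benzoyloxy-9-(tert-butyldimethylsilyloxy)-4,4,10-trimethyl-cis-decalin-5-ol | CC(C)(C)[Si](C)(C)O[C@H]1CCC[C@@]2(O)C(C)(C)[C@@H](OC(=O)c3ccccc3)CC[C@@]12C | intermediate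
14 | 3-benzoyloxy-9-(tert-butyldimethylsilyloxy)-4,4,10-trimethyloctalin with C5=C6 alkene (3-O and 9-O trans to the C10 methyl) | CC(C)(C)[Si](C)(C)O[C@H]1CCC=C2C(C)(C)[C@@H](OC(=O)c3ccccc3)CC[C@@]12C | intermediate
15 | 3-benzoyloxy-4,4,10-trimethyloctalin-9-ol with C5=C6 alkene | O[C@H]1CCC=C2C(C)(C)[C@@H](OC(=O)c3ccccc3)CC[C@@]12C | intermediate
16 | 3-benzoyloxy-4,4,10-trimethyl-trans-decalin-9-ol (H5 and 3-O and 9-OH all trans to the C10 methyl) | O[C@H]1CCC[C@@H]2C(C)(C)[C@@H](OC(=O)c3ccccc3)CC[C@@]12C | intermediate
17 | 3-benzoyloxy-4,4,10-trimethyl-trans-decalin-9-one | O=C1CCC[C@@H]2C(C)(C)[C@@H](OC(=O)c3ccccc3)CC[C@@]12C | intermediate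
18 | 3-benzoyloxy-4,4,10-trimethyl-trans-octal-8-en-9-yl trifluoromethanesulfonate | FC(F)(F)S(=O)(=O)OC1=CCC[C@@H]2C(C)(C)[C@@H](OC(=O)c3ccccc3)CC[C@@]12C | intermediate
19 | 2-(2-bromoethyl)-2-methyl-1,3-dioxolane | CC1(CCBr)OCCO1 | starting material
20 | [2-(2-methyl-1,3-dioxolan-2-yl)ethyl]zinc bromide | CC1(CC[Zn]Br)OCCO1 | intermediate
21 | 3-benzoyloxy-13,13-ethylenedioxy-14,15,17-trinorlabd-8-ene | CC1(OCCO1)CCC2=CCC[C@@H]3C(C)(C)[C@@H](OC(=O)c4ccccc4)CC[C@@]23C | intermediate
22 | C8 alkylborane from 21 (drawn as the monoalkylborane; boron and H9 trans to the C10 methyl) | CC1(OCCO1)CC[C@@H]2[C@@H](B)CC[C@@H]3C(C)(C)[C@@H](OC(=O)c4ccccc4)CC[C@@]23C | intermediate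
23 | 3-benzoyloxy-13,13-ethylenedioxy-14,15,17-trinorlabdan-8-ol (8-OH and H9 trans to the C10 methyl) | CC1(OCCO1)CC[C@@H]2[C@@H](O)CC[C@@H]3C(C)(C)[C@@H](OC(=O)c4ccccc4)CC[C@@]23C | intermediate
24 | 3-benzoyloxy-13,13-ethylenedioxy-14,15,17-trinorlabdan-8-one (H9 trans to the C10 methyl) | CC1(OCCO1)CC[C@@H]2C(=O)CC[C@@H]3C(C)(C)[C@@H](OC(=O)c4ccccc4)CC[C@@]23C | intermediate
25 | 3-benzoyloxy-13,13-ethylenedioxy-14,15,17-trinorlabd-7-en-8-yl trifluoromethanesulfonate | CC1(OCCO1)CC[C@@H]2C(OS(=O)(=O)C(F)(F)F)=CC[C@@H]3C(C)(C)[C@@H](OC(=O)c4ccccc4)CC[C@@]23C | intermediate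
26 | (3S,5S,9R,10S)-3-benzoyloxy-13,13-ethylenedioxy-14,15-dinorlabd-7-ene | CC1(OCCO1)CC[C@@H]2C(C)=CC[C@@H]3C(C)(C)[C@@H](OC(=O)c4ccccc4)CC[C@@]23C | intermediate
27 | (3S,5S,9R,10S)-3-benzoyloxy-14,15-dinorlabd-7-en-13-one | CC(=O)CC[C@@H]1C(C)=CC[C@@H]2C(C)(C)[C@@H](OC(=O)c3ccccc3)CC[C@@]12C | intermediate
28 | ethyl (3S,5S,9R,10S,13E)-3-benzoyloxylabda-7,13-dien-15-oate | CCOC(=O)/C=C(\C)CC[C@@H]1C(C)=CC[C@@H]2C(C)(C)[C@@H](OC(=O)c3ccccc3)CC[C@@]12C | intermediate
29 | (3S,5S,9R,10S,13E)-labda-7,13-diene-3,15-diol | OC/C=C(\C)CC[C@@H]1C(C)=CC[C@@H]2C(C)(C)[C@@H](O)CC[C@@]12C | intermediate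
30 | (S)-3-methylpentanoic acid | CC[C@H](C)CC(=O)O | starting material
31 | (3S,5S,9R,10S,13E)-3-hydroxylabda-7,13-dien-15-yl (S)-3-methylpentanoate | CC[C@H](C)CC(=O)OC/C=C(\C)CC[C@@H]1C(C)=CC[C@@H]2C(C)(C)[C@@H](O)CC[C@@]12C | intermediate
32 | Meldrum's acid (2,2-dimethyl-1,3-dioxane-4,6-dione) | CC1(C)OC(=O)CC(=O)O1 | starting material
33 | (3S,5S,9R,10S,13E)-3-(carboxyacetoxy)labda-7,13-dien-15-yl (S)-3-methylpentanoate | CC[C@H](C)CC(=O)OC/C=C(\C)CC[C@@H]1C(C)=CC[C@@H]2C(C)(C)[C@@H](OC(=O)CC(=O)O)CC[C@@]12C | target

## Step count and risks

Total step count: 25. Longest linear sequence: 25 steps, from 1 to 33; compounds 19, 30 and 32 are bought and enter in steps 16, 24 and 25.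

**Key step (step 8).** The most likely failure is hydride transfer without C–C bond formation. The tetrasubstituted enolate may be silylated or protonated faster than it adds to a ketone next to quaternary C10, because the closure creates three contiguous fully substituted carbons (C4, C5, C10). Alternatively the aldolate may revert before it is trapped. The fallback separates enolate formation from bond formation and activates the ketone instead. It sets out from 9: 1,4-hydrosilylation with Et3SiH and RhCl(PPh3)3 should give the triethylsilyl enol ether F1, and TiCl4 in CH2Cl2 at −78 °C should then close ring A by an intramolecular Mukaiyama aldol addition. Aqueous work-up returns to the route at ketol 11.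

**Step 9.** Internal hydride delivery may fail. The tertiary C5 hydroxyl exchanges slowly with the acetoxyborohydride and is equatorial on ring A in the preferred conformer of the cis-decalin, so ring A must leave its chair to bring boron over C3. The result would be a slow reduction or loss of facial control. The fallback changes the order and relies on reagent bulk in a trans-type framework. From 11, dehydration (SOCl2, pyridine) should give the β,γ-unsaturated ketone F2. LiBH(s-Bu)3 at −78 °C attacks such 4,4-dimethyl-3-ketones from the equatorial direction and should give the axial alcohol F3, and benzoylation returns to the route at 14.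

**Step 13.** The C5=C6 alkene is trisubstituted and lies between two quaternary carbons, so the risk is no turnover, catalyst deactivation before conversion, or weak facial discrimination. The fallback is hydrogen-atom-transfer hydrogenation with Mn(dpm)3, PhSiH3 and t-BuOOH in i-PrOH. It proceeds through the C5 tertiary radical and is governed by the stability of the trans-fused product, not by approach of a metal complex to the alkene. It sets out from 15 and comes back at 16 and makes no new compound (F0).

**Step 22.** Geometric selectivity may be incomplete: the two substituents on the ketone carbonyl differ little in size, so a substantial share of the Z enoate and loss on separation are possible. The fallback builds the alkene by stereospecific syn-carbometalation. From 27, KN(SiMe3)2 and PhNTf2 at −78 °C should give the terminal enol triflate F4, and LiN(i-Pr)2 at −78 °C should eliminate it to the terminal alkyne F5. Zirconium-catalysed carboalumination (Me3Al, Cp2ZrCl2) and quenching of the alkenylalane with ClCO2Et then return to the route at 28 as the E isomer only.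

**Step 25.** The axial C3 hydroxyl next to quaternary C4 may open Meldrum's acid too slowly, so that decomposition of the reagent or decarboxylation of the half ester on long heating takes over. The fallback uses a protected malonate. From 31, acylation with 3-oxo-3-[2-(trimethylsilyl)ethoxy]propanoic acid (DCC, DMAP) should give the mixed malonate F6, and Bu4NF buffered with AcOH removes the silylethyl group and comes back to the route at 33.

## Further compounds

F1 | step 8 | triethylsilyl enol ether of 9 (tetrasubstituted enol, ring ketone free) | CC(C)=C(O[Si](CC)(CC)CC)CC[C@@]1(C)[C@@H](O[Si](C)(C)C(C)(C)C)CCCC1=O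
F2 | step 9 | 9-(tert-butyldimethylsilyloxy)-4,4,10-trimethyloctalin-3-one with C5=C6 alkene | CC(C)(C)[Si](C)(C)O[C@H]1CCC=C2C(C)(C)C(=O)CC[C@@]12C
F3 | step 9 | 9-(tert-butyldimethylsilyloxy)-4,4,10-trimethyloctalin-3-ol with C5=C6 alkene (3-OH axial, trans to the C10 methyl) | CC(C)(C)[Si](C)(C)O[C@H]1CCC=C2C(C)(C)[C@@H](O)CC[C@@]12C
F0 | step 13 | none | none
F4 | step 22 | (3S,5S,9R,10S)-3-benzoyloxy-14,15-dinorlabda-7,13(16)-dien-13-yl trifluoromethanesulfonate | C=C(OS(=O)(=O)C(F)(F)F)CC[C@@H]1C(C)=CC[C@@H]2C(C)(C)[C@@H](OC(=O)c3ccccc3)CC[C@@]12C
F5 | step 22 | (3S,5S,9R,10S)-3-benzoyloxy-15,16-dinorlabd-7-en-13-yne | C#CCC[C@@H]1C(C)=CC[C@@H]2C(C)(C)[C@@H](OC(=O)c3ccccc3)CC[C@@]12C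
F6 | step 25 | 2-(trimethylsilyl)ethyl malonate of 31 at C3 | CC[C@H](C)CC(=O)OC/C=C(\C)CC[C@@H]1C(C)=CC[C@@H]2C(C)(C)[C@@H](OC(=O)CC(=O)OCC[Si](C)(C)C)CC[C@@]12C
A1 | alternative 1 | acyclic (E)-enoyl oxazolidinone with ketal at C3 and (E,E)-silyloxydiene at C5–C8 | O=C1OCCN1C(=O)/C=C(\C)CCC2(OCCO2)C(C)(C)/C=C/C=C/O[Si](C)(C)C(C)(C)C
A2 | alternative 1 | trans-fused bicyclic imide with C8 silyl ether and C6=C7 alkene | O=C1OCCN1C(=O)[C@@H]2[C@H](O[Si](C)(C)C(C)(C)C)C=C[C@@H]3C(C)(C)C4(OCCO4)CC[C@@]23C
A3 | alternative 2 | 6-allyl-2,6-dimethyl-5-(2-methylbut-3-en-2-yl)cyclohex-2-enone (ring B with C10 allyl and C5 dimethylallyl) | O=C1C(C)=CC[C@H](C(C)(C)C=C)[C@@]1(C)CC=C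
A4 | alternative 2 | trans-fused bicyclic enone with C2=C3 alkene | O=C1C(C)=CC[C@@H]2C(C)(C)C=CC[C@@]12C
A5 | alternative 3 | (E)-1-(dimethylamino)-3-(tert-butyldimethylsilyloxy)buta-1,3-diene | CN(C)/C=C/C(=C)O[Si](C)(C)C(C)(C)C
A6 | alternative 3 | (E)-2-methylhexa-2,5-dienal | C=CC/C=C(\C)C=O
A7 | alternative 3 | 5-allyl-4-formyl-4-methylcyclohex-2-enone (allyl cis to methyl) | C=CC[C@@H]1CC(=O)C=C[C@@]1(C)C=O
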